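**Plan**

- Ring A of evelynin is a 1,4-benzoquinone whose C1 carbonyl lies between the two methoxy-bearing carbons C2 and C6, with the ketopropyl chain on C3 and hydrogen on C5. C1–C4 therefore correspond to a squaric acid core and C5–C6 to methoxyacetylene.
- Retrosynthesis: (a) unmask the aryl ketone from a dioxolane; (b) cut C1–C6 of ring A (re-forming C1–C4) to a 4-hydroxy-4-(methoxyethynyl)cyclobutenone; (c) cut C3–CH2 (chain alkyllithium) and C4–alkyne (lithium methoxyacetylide), both back to dimethyl squarate; (d) cut aryl–C(=O) of the chain (Friedel–Crafts).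
- Forward: the chain arm is made in steps 1–3 and methoxyacetylene in step 4. The acetylide is joined to the squarate first (step 5), the chain second with 1,3-carbonyl transposition (step 6), the hydroxyl is freed (step 7), ring A is closed by thermal ring expansion (step 8) and the ketone is released (step 9).
- Stereochemistry: evelynin has no stereocentre. The one stereocentre of the cyclobutenones (C4) is carried as the racemate and disappears when ring A forms.

Key step: step 8

Remark on the chemistry: methoxyacetylene is assumed not to be a stock reagent and is prepared in step 4. A triethylsilyl ether is chosen for the tertiary hydroxyl as a compromise between resistance to O-to-O silyl migration in step 6 and easy removal in step 7.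

**Route**

Step 1
Reactants: 1 veratrole; 2 3-chloropropanoyl chloride
Product: 3 3-chloro-1-(3,4-dimethoxyphenyl)propan-1-one
Conditions: AlCl3 (1.1 equiv), CH2Cl2, 0 → 23 °C; cold aq. HCl quench
Reagents that add atoms: none
Why: Friedel–Crafts acylation; the acylium ion should attack veratrole para to one methoxy group, the only unhindered activated position, and the primary chloride is inert at this temperature.

Step 2
Reactants: 3 3-chloro-1-(3,4-dimethoxyphenyl)propan-1-one
Product: 4 2-(2-chloroethyl)-2-(3,4-dimethoxyphenyl)-1,3-dioxolane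
Conditions: HOCH2CH2OH (5 equiv), p-TsOH·H2O (cat.), PhH, reflux, Dean–Stark
Reagents that add atoms: ethylene glycol, OCCO
Why: Acid-catalysed ketalisation driven by azeotropic removal of water; it masks the aryl ketone against the carbanion chemistry of step 6, and the non-basic medium should not eliminate HCl from the β-chloro ketone.

Step 3
Reactants: 4 2-(2-chloroethyl)-2-(3,4-dimethoxyphenyl)-1,3-dioxolane
Product: 5 2-(3,4-dimethoxyphenyl)-2-(2-iodoethyl)-1,3-dioxolane
Conditions: NaI (3 equiv), NaHCO3 (0.1 equiv), 2-butanone, reflux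
Reagents that add atoms: sodium iodide, [Na+].[I-]
Why: Finkelstein exchange (SN2 at a primary carbon, driven by precipitation of NaCl) supplies the iodide needed for fast iodine–lithium exchange, and the bicarbonate keeps the ketal safe from traces of acid.

Step 4
Reactants: 6 chloroacetaldehyde dimethyl acetal
Product: 8 methoxyacetylene, via sodium methoxyacetylide 7 (not isolated)
Conditions: NaNH2 (3.1 equiv), liq. NH3, −33 °C; evaporate NH3; sat. aq. NaCl, −20 °C; distil the volatile alkyne into THF at −78 °C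
Reagents that add atoms: none
Why: Two successive β-eliminations (methanol, then HCl) and deprotonation by sodium amide give acetylide 7, and aqueous quench releases the ynol ether; this is the classical dehydrohalogenation route from α-chloro acetals to 1-alkynyl ethers.

Step 5
Reactants: 9 dimethyl squarate; 8 methoxyacetylene
Product: 12 racemic 2,3-dimethoxy-4-(methoxyethynyl)-4-(triethylsilyloxy)cyclobut-2-en-1-one, via lithium methoxyacetylide 10 (not isolated), via lithium cyclobutenolate 11 (not isolated)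
Conditions: 8 (1.1 equiv), n-BuLi, THF, −78 °C; cannulate into 9, THF, −78 °C; Et3SiOTf (1.1 equiv), −78 °C; Et3N, aq. NaHCO3
Reagents that add atoms: triethylsilyl trifluoromethanesulfonate, CC[Si](CC)(CC)OS(=O)(=O)C(F)(F)F
Why: 1,2-Addition of a lithium acetylide to one of the two equivalent vinylogous-ester carbonyls of the squarate should stop at mono-addition because alkoxide 11 deactivates the second carbonyl; trapping 11 on oxygen in situ gives the silyl ether, whose new stereocentre forms as the racemate with no control needed.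

Step 6
Reactants: 5 2-(3,4-dimethoxyphenyl)-2-(2-iodoethyl)-1,3-dioxolane; 12 racemic 2,3-dimethoxy-4-(methoxyethynyl)-4-(triethylsilyloxy)cyclobut-2-en-1-one
Product: 16 racemic 3-{2-[2-(3,4-dimethoxyphenyl)-1,3-dioxolan-2-yl]ethyl}-2-methoxy-4-(methoxyethynyl)-4-(triethylsilyloxy)cyclobut-2-en-1-one, via alkyllithium 13 (not isolated), via lithium alkoxide 14 (not isolated), via allylic trifluoroacetate 15 (not isolated)
Conditions: 5 (1.3 equiv), t-BuLi (2.6 equiv), Et2O–pentane, −78 °C; 12, THF, −78 °C; (CF3CO)2O (1.4 equiv), −78 °C; pyridine, then aq. NaHCO3, −78 → 0 °C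
Reagents that add atoms: water, O
Why: Iodine–lithium exchange gives primary alkyllithium 13, which adds 1,2 to the remaining vinylogous-ester carbonyl; trifluoroacetylation of alkoxide 14 and ionisation of 15 give a methoxy-stabilised cyclobutenyl cation that water captures at the distal methoxy carbon with loss of methanol (a Stork–Danheiser-type 1,3-carbonyl transposition as used on squarate bis-adducts), so the chain ends on the ring carbon remote from the new ketone, while the silyl ether, a poor leaving group held at −78 °C, keeps the propargylic oxygen in place.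

Step 7
Reactants: 16 racemic 3-{2-[2-(3,4-dimethoxyphenyl)-1,3-dioxolan-2-yl]ethyl}-2-methoxy-4-(methoxyethynyl)-4-(triethylsilyloxy)cyclobut-2-en-1-one
Product: 17 racemic 3-{2-[2-(3,4-dimethoxyphenyl)-1,3-dioxolan-2-yl]ethyl}-4-hydroxy-2-methoxy-4-(methoxyethynyl)cyclobut-2-en-1-one
Conditions: Bu4NF, AcOH (1:1), THF, 0 °C
Reagents that add atoms: none
Why: Fluoride cleaves the Si–O bond, and the acetic acid buffer protonates the tertiary alkoxide at once so that it cannot open the strained ring; the near-neutral medium should spare both the ynol ether and the dioxolane.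

Step 8
Reactants: 17 racemic 3-{2-[2-(3,4-dimethoxyphenyl)-1,3-dioxolan-2-yl]ethyl}-4-hydroxy-2-methoxy-4-(methoxyethynyl)cyclobut-2-en-1-one
Product: 20 evelynin ethylene ketal (3-{2-[2-(3,4-dimethoxyphenyl)-1,3-dioxolan-2-yl]ethyl}-2,6-dimethoxycyclohexa-2,5-diene-1,4-dione), via enynylketene 18 (not isolated), via ring diradical 19 (not isolated)
Conditions: PhMe (0.01 M, degassed), 110 °C, Ar, dark
Reagents that add atoms: none
Why: Heat should break the C1–C4 bond of 17 in a conrotatory 4π electrocyclic opening in which the donor hydroxyl rotates away from the ring, so that in ketene 18 the methoxyethynyl group stands cis to the ketene unit. C1 of the ketene then attacks the methoxy-bearing alkyne terminus C6 to give the aromatic diradical 19 (phenoxyl oxygen on C1, σ-radical at C5), and a shift of the hydroxyl hydrogen from the C4 oxygen to C5 gives the quinone with no oxidant; the closest known reaction type is the Moore rearrangement of 4-alkynyl-4-hydroxycyclobutenones. Ring A closes by formation of the C1–C6 bond, a six-membered closure that is endo at the alkyne, with C1–C4 taken from the squarate core and C5–C6 from the alkyne. No stereocentre is formed, and the single stereocentre of 17 is erased. The step needs closure at C6 and not at C5 (six- over five-membered ring), which should follow from the methoxy terminus because, unlike aryl, silyl or ester groups, it gives no stabilised exocyclic vinyl radical, and the non-polar solvent disfavours a charge-separated closure at C5. The 2,6- and not 2,5-dimethoxy pattern is fixed beforehand because the chain already sits on C3, remote from the ketone, and the ring methoxy group on C2.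

Step 9
Reactants: 20 evelynin ethylene ketal
Product: 21 evelynin
Conditions: 0.5 M aq. HCl, THF, 23 °C
Reagents that add atoms: water, O
Why: Acid-catalysed hydrolysis of the dioxolane through an oxocarbenium ion stabilised by the 3,4-dimethoxyphenyl group should be fast under conditions too mild to hydrolyse the vinylogous-ester methoxy groups of the quinone.

**Compound list**

1 | veratrole (1,2-dimethoxybenzene) | COc1ccccc1OC | starting material
2 | 3-chloropropanoyl chloride | ClCCC(Cl)=O | starting material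
3 | 3-chloro-1-(3,4-dimethoxyphenyl)propan-1-one | COc1ccc(cc1OC)C(=O)CCCl | intermediate
4 | 2-(2-chloroethyl)-2-(3,4-dimethoxyphenyl)-1,3-dioxolane | COc1ccc(cc1OC)C1(CCCl)OCCO1 | intermediate
5 | 2-(3,4-dimethoxyphenyl)-2-(2-iodoethyl)-1,3-dioxolane | COc1ccc(cc1OC)C1(CCI)OCCO1 | intermediate
6 | chloroacetaldehyde dimethyl acetal (2-chloro-1,1-dimethoxyethane) | COC(CCl)OC | starting material
7 | sodium methoxyacetylide | [Na+].[C-]#COC | intermediate
8 | methoxyacetylene (methoxyethyne) | C#COC | intermediate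
9 | dimethyl squarate (3,4-dimethoxycyclobut-3-ene-1,2-dione) | COC1=C(OC)C(=O)C1=O | starting material
10 | lithium methoxyacetylide | [Li]C#COC | intermediate
11 | lithium 2,3-dimethoxy-1-(methoxyethynyl)-4-oxocyclobut-2-en-1-olate (racemic) | [Li+].[O-]C1(C#COC)C(OC)=C(OC)C1=O | intermediate
12 | racemic 2,3-dimethoxy-4-(methoxyethynyl)-4-(triethylsilyloxy)cyclobut-2-en-1-one | CC[Si](CC)(CC)OC1(C#COC)C(OC)=C(OC)C1=O | intermediate
13 | {2-[2-(3,4-dimethoxyphenyl)-1,3-dioxolan-2-yl]ethyl}lithium | [Li]CCC1(OCCO1)c2ccc(OC)c(OC)c2 | intermediate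
14 | lithium 1-{2-[2-(3,4-dimethoxyphenyl)-1,3-dioxolan-2-yl]ethyl}-2,3-dimethoxy-4-(methoxyethynyl)-4-(triethylsilyloxy)cyclobut-2-en-1-olate (racemic, mixture of diastereomers) | [Li+].[O-]C1(CCC2(OCCO2)c3ccc(OC)c(OC)c3)C(OC)=C(OC)C1(O[Si](CC)(CC)CC)C#COC | intermediate
15 | 1-{2-[2-(3,4-dimethoxyphenyl)-1,3-dioxolan-2-yl]ethyl}-2,3-dimethoxy-4-(methoxyethynyl)-4-(triethylsilyloxy)cyclobut-2-en-1-yl trifluoroacetate (racemic, mixture of diastereomers) | FC(F)(F)C(=O)OC1(CCC2(OCCO2)c3ccc(OC)c(OC)c3)C(OC)=C(OC)C1(O[Si](CC)(CC)CC)C#COC | intermediate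
16 | racemic 3-{2-[2-(3,4-dimethoxyphenyl)-1,3-dioxolan-2-yl]ethyl}-2-methoxy-4-(methoxyethynyl)-4-(triethylsilyloxy)cyclobut-2-en-1-one | CC[Si](CC)(CC)OC1(C#COC)C(CCC2(OCCO2)c3ccc(OC)c(OC)c3)=C(OC)C1=O | intermediate
17 | racemic 3-{2-[2-(3,4-dimethoxyphenyl)-1,3-dioxolan-2-yl]ethyl}-4-hydroxy-2-methoxy-4-(methoxyethynyl)cyclobut-2-en-1-one | COC#CC1(O)C(CCC2(OCCO2)c3ccc(OC)c(OC)c3)=C(OC)C1=O | intermediate
18 | (3E)-3-{2-[2-(3,4-dimethoxyphenyl)-1,3-dioxolan-2-yl]ethyl}-4-hydroxy-2,6-dimethoxyhexa-1,3-dien-5-yn-1-one (enynylketene; hydroxyl trans and alkynyl cis to the ketene carbon across C3=C4) | O=C=C(OC)/C(CCC1(OCCO1)c2ccc(OC)c(OC)c2)=C(\C#COC)O | intermediate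
19 | 3-{2-[2-(3,4-dimethoxyphenyl)-1,3-dioxolan-2-yl]ethyl}-4-hydroxy-2,6-dimethoxyphenoxyl-5-yl diradical (phenoxyl oxygen on C1, σ-radical at C5) | COc1[c]c(O)c(CCC2(OCCO2)c3ccc(OC)c(OC)c3)c(OC)c1[O] | intermediate
20 | evelynin ethylene ketal, 3-{2-[2-(3,4-dimethoxyphenyl)-1,3-dioxolan-2-yl]ethyl}-2,6-dimethoxycyclohexa-2,5-diene-1,4-dione | COC1=CC(=O)C(CCC2(OCCO2)c3ccc(OC)c(OC)c3)=C(OC)C1=O | intermediate
21 | evelynin, 3-[3-(3,4-dimethoxyphenyl)-3-oxopropyl]-2,6-dimethoxycyclohexa-2,5-diene-1,4-dione (achiral) | COC1=CC(=O)C(CCC(=O)c2ccc(OC)c(OC)c2)=C(OC)C1=O | target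

**Count and risks**

Total step count: 9. Longest linear sequence: 7 steps (steps 1, 2, 3, 6, 7, 8, 9 from veratrole); the alkyne arm (steps 4 and 5) joins at step 6.

Step 6 (chain addition and transposition). What may go wrong:
- the γ-dialkoxy alkyllithium may be lost by 1,3-elimination or proton transfer;
- the silyl group may shift to the newly formed alkoxide before acylation, so that the wrong carbinol ionises;
- the anhydride may acylate the ynol ether instead of the alkoxide.

The fallback sets out from iodide 5 and silyl ether 12 and comes back at 16. Magnesium insertion into 5 (Mg, Et2O, 0–20 °C) should give {2-[2-(3,4-dimethoxyphenyl)-1,3-dioxolan-2-yl]ethyl}magnesium iodide F1. Anhydrous CeCl3 in THF at −78 °C should convert it into dichloro{2-[2-(3,4-dimethoxyphenyl)-1,3-dioxolan-2-yl]ethyl}cerium F2, a much less basic and more oxophilic carbanion whose alkoxide adduct is a poor partner for silyl transfer. Addition of F2 to 12 and an aqueous NH4Cl quench should release 1-{2-[2-(3,4-dimethoxyphenyl)-1,3-dioxolan-2-yl]ethyl}-2,3-dimethoxy-4-(methoxyethynyl)-4-(triethylsilyloxy)cyclobut-2-en-1-ol F3, which is isolated. The transposition is then run as a separate operation, with (CF3CO)2O and excess pyridine in CH2Cl2 at −40 °C followed by aqueous NaHCO3, through trifluoroacetate 15 to 16.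

Step 8 (ring expansion). What may go wrong:
- the ketene may close onto the proximal alkyne carbon and give a five-membered alkylidene cyclopentenedione;
- the ynol ether may decompose thermally before the four-membered ring opens.

The fallback sets out from 17 and comes back at 20. It replaces the diradical closure by a 6π electrocyclisation that can only give a six-membered ring. Semi-hydrogenation of 17 (H2, Pd/CaCO3 poisoned with Pb(OAc)2, i.e. Lindlar catalyst, quinoline, EtOAc, 0 °C) should give racemic 3-{2-[2-(3,4-dimethoxyphenyl)-1,3-dioxolan-2-yl]ethyl}-4-hydroxy-2-methoxy-4-[(Z)-2-methoxyethenyl]cyclobut-2-en-1-one F4. Heating F4 in toluene at 110 °C should open it to (3E,5Z)-3-{2-[2-(3,4-dimethoxyphenyl)-1,3-dioxolan-2-yl]ethyl}-4-hydroxy-2,6-dimethoxyhexa-1,3,5-trien-1-one F5. This should cyclise to 3-{2-[2-(3,4-dimethoxyphenyl)-1,3-dioxolan-2-yl]ethyl}-4-hydroxy-2,6-dimethoxycyclohexa-2,4-dien-1-one F6 and tautomerise to 3-{2-[2-(3,4-dimethoxyphenyl)-1,3-dioxolan-2-yl]ethyl}-2,6-dimethoxybenzene-1,4-diol F7. Oxidation of F7 with Ag2O (MgSO4, Et2O, 23 °C) should give quinone ketal 20.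

Step 7 (release of the hydroxyl). What may go wrong:
- the alkoxide formed on desilylation may open or fragment the strained hydroxy ketone;
- cleavage may stay incomplete under the buffered conditions.

The fallback sets out from 16 and comes back at 21. It keeps the silyl ether through the ring expansion, using the silyl-migration variant of the same rearrangement that is known for trimethylsilyl ethers. Heating 16 in p-xylene at 138 °C should give (3E)-3-{2-[2-(3,4-dimethoxyphenyl)-1,3-dioxolan-2-yl]ethyl}-2,6-dimethoxy-4-(triethylsilyloxy)hexa-1,3-dien-5-yn-1-one F8. Closure should give 3-{2-[2-(3,4-dimethoxyphenyl)-1,3-dioxolan-2-yl]ethyl}-2,6-dimethoxy-4-(triethylsilyloxy)phenoxyl-5-yl diradical F9. Transfer of the silyl group from oxygen to C5 should give 3-{2-[2-(3,4-dimethoxyphenyl)-1,3-dioxolan-2-yl]ethyl}-2,6-dimethoxy-5-(triethylsilyl)cyclohexa-2,5-diene-1,4-dione F10. Brief treatment of F10 with CF3CO2H in wet CH2Cl2 (0 → 23 °C) should bring about ipso-protodesilylation at C5, a β-silyl vinylogous-ester position, and cleave the dioxolane in the same operation, giving evelynin 21.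

**Further compounds**

F1 | step 6 | {2-[2-(3,4-dimethoxyphenyl)-1,3-dioxolan-2-yl]ethyl}magnesium iodide | I[Mg]CCC1(OCCO1)c2ccc(OC)c(OC)c2
F2 | step 6 | dichloro{2-[2-(3,4-dimethoxyphenyl)-1,3-dioxolan-2-yl]ethyl}cerium | Cl[Ce](Cl)CCC1(OCCO1)c2ccc(OC)c(OC)c2
F3 | step 6 | 1-{2-[2-(3,4-dimethoxyphenyl)-1,3-dioxolan-2-yl]ethyl}-2,3-dimethoxy-4-(methoxyethynyl)-4-(triethylsilyloxy)cyclobut-2-en-1-ol (racemic, mixture of diastereomers) | OC1(CCC2(OCCO2)c3ccc(OC)c(OC)c3)C(OC)=C(OC)C1(O[Si](CC)(CC)CC)C#COC
F4 | step 8 | racemic 3-{2-[2-(3,4-dimethoxyphenyl)-1,3-dioxolan-2-yl]ethyl}-4-hydroxy-2-methoxy-4-[(Z)-2-methoxyethenyl]cyclobut-2-en-1-one | CO/C=C\C1(O)C(CCC2(OCCO2)c3ccc(OC)c(OC)c3)=C(OC)C1=O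
F5 | step 8 | (3E,5Z)-3-{2-[2-(3,4-dimethoxyphenyl)-1,3-dioxolan-2-yl]ethyl}-4-hydroxy-2,6-dimethoxyhexa-1,3,5-trien-1-one | O=C=C(OC)/C(CCC1(OCCO1)c2ccc(OC)c(OC)c2)=C(\C=C/OC)O
F6 | step 8 | racemic 3-{2-[2-(3,4-dimethoxyphenyl)-1,3-dioxolan-2-yl]ethyl}-4-hydroxy-2,6-dimethoxycyclohexa-2,4-dien-1-one | COC1C=C(O)C(CCC2(OCCO2)c3ccc(OC)c(OC)c3)=C(OC)C1=O
F7 | step 8 | 3-{2-[2-(3,4-dimethoxyphenyl)-1,3-dioxolan-2-yl]ethyl}-2,6-dimethoxybenzene-1,4-diol | COc1cc(O)c(CCC2(OCCO2)c3ccc(OC)c(OC)c3)c(OC)c1O
F8 | step 7 | (3E)-3-{2-[2-(3,4-dimethoxyphenyl)-1,3-dioxolan-2-yl]ethyl}-2,6-dimethoxy-4-(triethylsilyloxy)hexa-1,3-dien-5-yn-1-one | O=C=C(OC)/C(CCC1(OCCO1)c2ccc(OC)c(OC)c2)=C(\C#COC)O[Si](CC)(CC)CC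
F9 | step 7 | 3-{2-[2-(3,4-dimethoxyphenyl)-1,3-dioxolan-2-yl]ethyl}-2,6-dimethoxy-4-(triethylsilyloxy)phenoxyl-5-yl diradical | CC[Si](CC)(CC)Oc1[c]c(OC)c([O])c(OC)c1CCC2(OCCO2)c3ccc(OC)c(OC)c3
F10 | step 7 | 3-{2-[2-(3,4-dimethoxyphenyl)-1,3-dioxolan-2-yl]ethyl}-2,6-dimethoxy-5-(triethylsilyl)cyclohexa-2,5-diene-1,4-dione | COC1=C([Si](CC)(CC)CC)C(=O)C(CCC2(OCCO2)c3ccc(OC)c(OC)c3)=C(OC)C1=O
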